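**Retrosynthetic overview**
1. Target ⇐ 6,7-epoxide of the bicyclic trienone + angelic anhydride: C7–O by anti (SN2) opening at the allylic carbon, C6–O acylated in the same turnover; the epoxide ⇐ the cycloheptadiene by site- and face-selective O-transfer.
2. Cycloheptadiene ⇐ β,γ-unsaturated ketone (Shapiro) ⇐ allyl ketone + isopropenyl group by ring-closing metathesis.
3. Allyl ketone ⇐ bridged lactone ⇐ cis-ene-diol + ortho ester, by a [3,3] shift that trades the tertiary allylic C–O bond for the C4a–C5 bond (quaternary C5, cis ring fusion).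
4. cis-Ene-diol ⇐ cis-carveol by hydroxyl-directed ene oxygenation (the C–O bond that carries the later stereocontrol) ⇐ (S)-carvone.
5. Ring order: the six-membered ring and C9a come from (S)-carvone; the seven-membered ring is closed afterwards by metathesis.

Assumption: bicyclic compounds carry benzo[7]annulene locants (C1–C4, C4a, C5–C9, C9a), and angelic anhydride and trimethyl orthoisobutyrate are bought as catalogue reagents.

**Step 1**
Reactants: 1 (S)-(+)-carvone
Product: 2 (1S,5S)-2-methyl-5-(prop-1-en-2-yl)cyclohex-2-en-1-ol (cis-carveol)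
Conditions: NaBH4, CeCl3·7H2O, MeOH, 0 °C
Reagents that add atoms: none
Why: Luche 1,2-reduction; hydride adds axially to the Ce-activated carbonyl to give the diequatorial cis alcohol (1S, OH cis to the isopropenyl group) with no conjugate reduction.

**Step 2**
Reactants: 2 (1S,5S)-cis-carveol
Product: 4 (1S,2R,5R)-2-methyl-5-(prop-1-en-2-yl)cyclohex-3-ene-1,2-diol, via hydroperoxide 3 (not isolated)
Conditions: O2, tetraphenylporphyrin (cat.), visible light, CH2Cl2, −20 °C; then PPh3, 0 °C
Reagents that add atoms: dioxygen, O=O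
Why: Hydroxyl-directed Schenck ene reaction; singlet oxygen attacks only the trisubstituted ring alkene, bonds to C2 on the face of the C1 hydroxyl while the pseudo-axial H-4 on that face is abstracted (alkene moves to C3=C4), which sets the tertiary C2–O centre (2R) cis to OH and isopropenyl, and PPh3 reduces the hydroperoxide with retention.

**Step 3**
Reactants: 4 (1S,2R,5R)-2-methyl-5-(prop-1-en-2-yl)cyclohex-3-ene-1,2-diol; 5 trimethyl orthoisobutyrate
Product: 8 (1S,5S,9R)-4,4,7-trimethyl-9-(prop-1-en-2-yl)-2-oxabicyclo[3.2.2]non-6-en-3-one, via cyclic ortho ester 6 (not isolated), via ketene acetal 7 (not isolated)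
Conditions: EtCO2H (5 mol %), o-xylene, 140 °C, MeOH distilled off
Reagents that add atoms: none
Why: Proposed new method: the cis-diol and the ortho ester give a cyclic ortho ester, acid-catalysed loss of methanol gives a 2-isopropylidene-1,3-dioxolane in which only the O–C2 bond is allylic, and a boat-like [3,3] shift then places the Me2C terminus on C4 on the face of the departing C2–O bond (suprafacial 1,3-chirality transfer), creating the quaternary carbon and the new stereocentre cis to the isopropenyl group while the second oxygen keeps the acyl group as a bridged seven-membered lactone; the closest known reaction types are the Johnson ortho ester Claisen rearrangement of tertiary allylic alcohols and the Claisen ring expansion of 2-methylene-4-vinyl-1,3-dioxolanes to seven-membered lactones, neither shown for a ring alkene giving a bridged lactone or for a tetrasubstituted ketene acetal.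

**Step 4**
Reactants: 8 bridged lactone; 9 allylmagnesium bromide
Product: 10 2-[(1S,4S,6R)-4-hydroxy-3-methyl-6-(prop-1-en-2-yl)cyclohex-2-en-1-yl]-2-methylhex-5-en-3-one
Conditions: CH2=CHCH2MgBr (1.1 equiv), THF, −78 °C; aq. NH4Cl
Reagents that add atoms: none
Why: Grignard mono-addition to a lactone; the bridged neopentyl magnesium hemiketalate persists at −78 °C and collapses only on quench, so the hindered α,α-dimethyl ketone is not attacked again and no stereocentre is touched.

**Step 5**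
Reactants: 10 hydroxy allyl ketone
Product: 11 (2S,4aS,9aR)-2-hydroxy-3,5,5,9-tetramethyl-1,2,4a,5,7,9a-hexahydro-6H-benzo[7]annulen-6-one
Conditions: second-generation Hoveyda–Grubbs catalyst RuCl2(H2IMes)(=CH-C6H4-2-OiPr) (5 mol %), 1,4-benzoquinone (10 mol %), toluene, 80 °C
Reagents that add atoms: none
Why: Ring-closing metathesis; the Ru carbene loads on the terminal allyl alkene and closes onto the cis-disposed isopropenyl group (gem-dimethyl effect) to give the trisubstituted cycloheptene, the cis ring fusion (4aS,9aR) being already fixed.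

**Step 6**
Reactants: 11 bicyclic hydroxy ketone
Product: 13 (2S,4aS,9aR)-3,5,5,9-tetramethyl-2,4a,5,9a-tetrahydro-1H-benzo[7]annulen-2-ol, via trisylhydrazone 12 (not isolated)
Conditions: 2,4,6-iPr3C6H2SO2NHNH2, HCl (cat.), THF, 25 °C; then n-BuLi (3.5 equiv), −78 to 0 °C; H2O
Reagents that add atoms: none
Why: Shapiro reaction; only C7 carries α-hydrogens, so the hydrazone dianion loses sulfinate and N2 in one direction and protonation of the vinyllithium gives the conjugated C6=C7/C8=C9 diene, the extra base covering the C2 alkoxide.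

**Step 7**
Reactants: 13 dienol
Product: 14 (4aS,9aR)-3,5,5,9-tetramethyl-1,4a,5,9a-tetrahydro-2H-benzo[7]annulen-2-one
Conditions: MnO2 (activated, excess), CH2Cl2, 25 °C
Reagents that add atoms: none
Why: MnO2 oxidation of an allylic alcohol; only the allylic C2 carbinol reacts, which unveils the enone under neutral conditions without touching the diene or the γ-stereocentre C4a.

**Step 8**
Reactants: 14 trienone
Product: 15 (4aS,6R,7S,9aR)-6,7-epoxy-3,5,5,9-tetramethyl-1,4a,5,6,7,9a-hexahydro-2H-benzo[7]annulen-2-one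
Conditions: Mn(salen)Cl [(S,S); salen = N,N′-bis(3,5-di-tert-butylsalicylidene)cyclohexane-1,2-diaminate; trivalent manganese] (5 mol %), 4-phenylpyridine N-oxide (20 mol %), NaOCl (aq., pH 11.3), CH2Cl2, 0 °C
Reagents that add atoms: sodium hypochlorite, [Na+].[O-]Cl
Why: Jacobsen–Katsuki epoxidation; the cis-disubstituted conjugated C6=C7 alkene next to the gem-dimethyl carbon (a chromene-like substrate) is expected to react ahead of the trisubstituted C8=C9 and the electron-poor enone, and the (S,S) catalyst (by analogy with indene and 2,2-dimethylchromene) and the convex face of the cis-fused bicycle (the face of H-4a and H-9a) both favour the 6R,7S epoxide.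

**Step 9**
Reactants: 15 vinyl epoxide; 16 angelic anhydride
Product: 17 (4aS,6R,7R,9aR)-3,5,5,9-tetramethyl-2-oxo-2,4a,5,6,7,9a-hexahydro-1H-benzo[7]annulene-6,7-diyl bis[(2Z)-2-methylbut-2-enoate]
Conditions: 16 (2.5 equiv), Co(salen)(O2CC(CH3)=CHCH3) [(S,S)-salen as in step 8; trivalent cobalt; preformed from Co(salen), angelic acid and air] (5 mol %), tert-butyl methyl ether, 25 °C
Reagents that add atoms: none
Why: Proposed new method: a trivalent cobalt salen carboxylate activates the oxirane as a Lewis acid while a second cobalt-bound angelate attacks the allylic C7 from the face opposite the oxirane oxygen (SN2, inversion; C6 is neopentyl and blocked), and the cobalt alkoxide formed at O6 is acylated by angelic anhydride, which returns cobalt angelate, so both esters arrive in one turnover with 7R set by inversion and 6R retained and with no acylation of a free neopentyl alcohol; the closest known reaction types are the cobalt–salen-catalysed ring opening of epoxides by carboxylic acids and the nucleophile-catalysed conversion of epoxides and anhydrides into trans-1,2-diesters, not shown for a vinyl epoxide or for an isomerisation-prone (Z)-enoic anhydride.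

**Compound list**
1 | (S)-(+)-carvone, (5S)-2-methyl-5-(prop-1-en-2-yl)cyclohex-2-en-1-one | CC1=CC[C@@H](CC1=O)C(C)=C | starting material
2 | (1S,5S)-2-methyl-5-(prop-1-en-2-yl)cyclohex-2-en-1-ol (cis-carveol) | CC1=CC[C@@H](C[C@@H]1O)C(C)=C | intermediate
3 | (1S,2R,5R)-2-hydroperoxy-2-methyl-5-(prop-1-en-2-yl)cyclohex-3-en-1-ol | C[C@@]1(OO)C=C[C@@H](C[C@@H]1O)C(C)=C | intermediate
4 | (1S,2R,5R)-2-methyl-5-(prop-1-en-2-yl)cyclohex-3-ene-1,2-diol | C[C@@]1(O)C=C[C@@H](C[C@@H]1O)C(C)=C | intermediate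
5 | trimethyl orthoisobutyrate (1,1,1-trimethoxy-2-methylpropane) | CC(C)C(OC)(OC)OC | starting material
6 | cyclic ortho ester of 4: 2-methoxy-2-(propan-2-yl)-1,3-dioxolane cis-fused through O1 and O2 of the cyclohexene (epimers at the ortho ester carbon) | C[C@@]12C=C[C@@H](C[C@@H]1OC(OC)(C(C)C)O2)C(C)=C | intermediate
7 | ketene acetal: 2-(propan-2-ylidene)-1,3-dioxolane cis-fused through O1 and O2 of the cyclohexene | C[C@@]12C=C[C@@H](C[C@@H]1OC(=C(C)C)O2)C(C)=C | intermediate
8 | (1S,5S,9R)-4,4,7-trimethyl-9-(prop-1-en-2-yl)-2-oxabicyclo[3.2.2]non-6-en-3-one | CC1=C[C@H]2[C@@H](C[C@@H]1OC(=O)C2(C)C)C(C)=C | intermediate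
9 | allylmagnesium bromide | C=CC[Mg]Br | starting material
10 | 2-[(1S,4S,6R)-4-hydroxy-3-methyl-6-(prop-1-en-2-yl)cyclohex-2-en-1-yl]-2-methylhex-5-en-3-one | CC1=C[C@@H]([C@@H](C[C@@H]1O)C(C)=C)C(C)(C)C(=O)CC=C | intermediate
11 | (2S,4aS,9aR)-2-hydroxy-3,5,5,9-tetramethyl-1,2,4a,5,7,9a-hexahydro-6H-benzo[7]annulen-6-one | C1C=C(C)[C@@H]2C[C@H](O)C(C)=C[C@@H]2C(C)(C)C1=O | intermediate
12 | 2,4,6-triisopropylbenzenesulfonylhydrazone of 11 at C6 | C1C=C(C)[C@@H]2C[C@H](O)C(C)=C[C@@H]2C(C)(C)C1=NNS(=O)(=O)c1c(C(C)C)cc(C(C)C)cc1C(C)C | intermediate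
13 | (2S,4aS,9aR)-3,5,5,9-tetramethyl-2,4a,5,9a-tetrahydro-1H-benzo[7]annulen-2-ol | C1=CC=C(C)[C@@H]2C[C@H](O)C(C)=C[C@@H]2C1(C)C | intermediate
14 | (4aS,9aR)-3,5,5,9-tetramethyl-1,4a,5,9a-tetrahydro-2H-benzo[7]annulen-2-one | C1=CC=C(C)[C@@H]2CC(=O)C(C)=C[C@@H]2C1(C)C | intermediate
15 | (4aS,6R,7S,9aR)-6,7-epoxy-3,5,5,9-tetramethyl-1,4a,5,6,7,9a-hexahydro-2H-benzo[7]annulen-2-one (oxirane oxygen on the face of H-4a and H-9a) | O1[C@H]2C=C(C)[C@@H]3CC(=O)C(C)=C[C@@H]3C(C)(C)[C@@H]12 | intermediate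
16 | angelic anhydride, (2Z)-2-methylbut-2-enoic anhydride | C/C=C(/C)C(=O)OC(=O)/C(C)=C\C | starting material
17 | (4aS,6R,7R,9aR)-3,5,5,9-tetramethyl-2-oxo-2,4a,5,6,7,9a-hexahydro-1H-benzo[7]annulene-6,7-diyl bis[(2Z)-2-methylbut-2-enoate] | C/C=C(/C)C(=O)O[C@@H]1C=C(C)[C@@H]2CC(=O)C(C)=C[C@@H]2C(C)(C)[C@H]1OC(=O)/C(C)=C\C | target

**Step count and risk**
Total steps: 9. Longest linear sequence: 9 (from (S)-carvone).

The three steps most likely to fail:

Step 3 (new bridging Claisen). The strained boat-like transition state may be too slow, and the acid may ionise the tertiary allylic C–O bond or isomerise the product to a fused five-membered lactone. The fallback uses known chemistry, sets out from 4 and comes back at 8. tBuMe2SiCl and imidazole silylate only the secondary hydroxyl to give (1R,4R,6S)-6-[(tert-butyldimethylsilyl)oxy]-1-methyl-4-(prop-1-en-2-yl)cyclohex-2-en-1-ol F1. KN(SiMe3)2 then isobutyryl chloride give (1R,4R,6S)-6-[(tert-butyldimethylsilyl)oxy]-1-methyl-4-(prop-1-en-2-yl)cyclohex-2-en-1-yl 2-methylpropanoate F2. A standard Ireland–Claisen rearrangement (LiN(iPr)2, Me3SiCl, THF, −78 to 60 °C, then H3O+) transfers the carbon suprafacially to give 2-[(1S,4S,6R)-4-[(tert-butyldimethylsilyl)oxy]-3-methyl-6-(prop-1-en-2-yl)cyclohex-2-en-1-yl]-2-methylpropanoic acid F3. Bu4NF gives 2-[(1S,4S,6R)-4-hydroxy-3-methyl-6-(prop-1-en-2-yl)cyclohex-2-en-1-yl]-2-methylpropanoic acid F4, and Yamaguchi lactonisation (2,4,6-trichlorobenzoyl chloride, Et3N, then DMAP, toluene) closes 8.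

Step 8 (site- and face-selective epoxidation). The trisubstituted C8=C9 alkene may compete, or the facial preference may be lower than predicted. The fallback sets the C6 and C7 centres by reagent-controlled allylboration before ring closure; it sets out from 8 and comes back at 17. iBu2AlH (CH2Cl2, −78 °C) gives the lactol (1S,5S,9R)-4,4,7-trimethyl-9-(prop-1-en-2-yl)-2-oxabicyclo[3.2.2]non-6-en-3-ol F5. Brown alkoxyallylboration with (Z)-γ-(methoxymethoxy)allyl-B(Ipc)2 (from allyl methoxymethyl ether, sec-BuLi, (−)-Ipc2BOMe and BF3·OEt2) gives the syn adduct (3R,4R)-2-[(1S,4S,6R)-4-hydroxy-3-methyl-6-(prop-1-en-2-yl)cyclohex-2-en-1-yl]-4-(methoxymethoxy)-2-methylhex-5-en-3-ol F6. Ring-closing metathesis with the catalyst of step 5 gives (2S,4aS,6R,7R,9aR)-7-(methoxymethoxy)-3,5,5,9-tetramethyl-2,4a,5,6,7,9a-hexahydro-1H-benzo[7]annulene-2,6-diol F7. MnO2 gives (4aS,6R,7R,9aR)-6-hydroxy-7-(methoxymethoxy)-3,5,5,9-tetramethyl-1,4a,5,6,7,9a-hexahydro-2H-benzo[7]annulen-2-one F8. HCl in MeOH gives (4aS,6R,7R,9aR)-6,7-dihydroxy-3,5,5,9-tetramethyl-1,4a,5,6,7,9a-hexahydro-2H-benzo[7]annulen-2-one F9. Yamaguchi bis-esterification with angelic acid (2,4,6-trichlorobenzoyl chloride, Et3N, toluene, 80 °C) then gives 17.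

Step 9 (new acylative epoxide opening). Risks are attack at C9, ionisation of the vinyl epoxide with loss of the anti relationship, and slow acyl transfer to the neopentyl alkoxide. The fallback uses known chemistry in two separate operations; it sets out from 15 and comes back at 17. Cs2CO3 and angelic acid in DMF (60 °C) open the oxirane at the allylic C7 by SN2 to give (4aS,6R,7R,9aR)-6-hydroxy-3,5,5,9-tetramethyl-2-oxo-2,4a,5,6,7,9a-hexahydro-1H-benzo[7]annulen-7-yl (2Z)-2-methylbut-2-enoate F10. The remaining neopentyl hydroxyl is then esterified with the preformed mixed anhydride of angelic acid and 2,4,6-trichlorobenzoyl chloride (Et3N, then DMAP, toluene, 80 °C) to give 17.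

**Further compounds**
F1 | step 3 | (1R,4R,6S)-6-[(tert-butyldimethylsilyl)oxy]-1-methyl-4-(prop-1-en-2-yl)cyclohex-2-en-1-ol | C[C@@]1(O)C=C[C@@H](C[C@@H]1O[Si](C)(C)C(C)(C)C)C(C)=C
F2 | step 3 | (1R,4R,6S)-6-[(tert-butyldimethylsilyl)oxy]-1-methyl-4-(prop-1-en-2-yl)cyclohex-2-en-1-yl 2-methylpropanoate | C[C@@]1(OC(=O)C(C)C)C=C[C@@H](C[C@@H]1O[Si](C)(C)C(C)(C)C)C(C)=C
F3 | step 3 | 2-[(1S,4S,6R)-4-[(tert-butyldimethylsilyl)oxy]-3-methyl-6-(prop-1-en-2-yl)cyclohex-2-en-1-yl]-2-methylpropanoic acid | CC1=C[C@@H]([C@@H](C[C@@H]1O[Si](C)(C)C(C)(C)C)C(C)=C)C(C)(C)C(=O)O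
F4 | step 3 | 2-[(1S,4S,6R)-4-hydroxy-3-methyl-6-(prop-1-en-2-yl)cyclohex-2-en-1-yl]-2-methylpropanoic acid | CC1=C[C@@H]([C@@H](C[C@@H]1O)C(C)=C)C(C)(C)C(=O)O
F5 | step 8 | (1S,5S,9R)-4,4,7-trimethyl-9-(prop-1-en-2-yl)-2-oxabicyclo[3.2.2]non-6-en-3-ol (lactol, both anomers) | CC1=C[C@H]2[C@@H](C[C@@H]1OC(O)C2(C)C)C(C)=C
F6 | step 8 | (3R,4R)-2-[(1S,4S,6R)-4-hydroxy-3-methyl-6-(prop-1-en-2-yl)cyclohex-2-en-1-yl]-4-(methoxymethoxy)-2-methylhex-5-en-3-ol | CC1=C[C@@H]([C@@H](C[C@@H]1O)C(C)=C)C(C)(C)[C@@H](O)[C@H](OCOC)C=C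
F7 | step 8 | (2S,4aS,6R,7R,9aR)-7-(methoxymethoxy)-3,5,5,9-tetramethyl-2,4a,5,6,7,9a-hexahydro-1H-benzo[7]annulene-2,6-diol | COCO[C@@H]1C=C(C)[C@@H]2C[C@H](O)C(C)=C[C@@H]2C(C)(C)[C@H]1O
F8 | step 8 | (4aS,6R,7R,9aR)-6-hydroxy-7-(methoxymethoxy)-3,5,5,9-tetramethyl-1,4a,5,6,7,9a-hexahydro-2H-benzo[7]annulen-2-one | COCO[C@@H]1C=C(C)[C@@H]2CC(=O)C(C)=C[C@@H]2C(C)(C)[C@H]1O
F9 | step 8 | (4aS,6R,7R,9aR)-6,7-dihydroxy-3,5,5,9-tetramethyl-1,4a,5,6,7,9a-hexahydro-2H-benzo[7]annulen-2-one | O[C@@H]1C=C(C)[C@@H]2CC(=O)C(C)=C[C@@H]2C(C)(C)[C@H]1O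
F10 | step 9 | (4aS,6R,7R,9aR)-6-hydroxy-3,5,5,9-tetramethyl-2-oxo-2,4a,5,6,7,9a-hexahydro-1H-benzo[7]annulen-7-yl (2Z)-2-methylbut-2-enoate | C/C=C(/C)C(=O)O[C@@H]1C=C(C)[C@@H]2CC(=O)C(C)=C[C@@H]2C(C)(C)[C@H]1O
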